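## The problem

Target 25 (CNP0313563.1) is the diester of a cyclopentane core with two copies of one acid, (3S,4E)-4-formyl-3-(2-oxoethyl)hex-4-enoic acid, so the work divides into a core diol and one acid used twice. The core, numbered here and throughout, carries a CH2O–acyl group at C1, a methyl group at C2, an O–acyl group at C3, an unsubstituted C4 and a free CH(CH2OH)2 arm at C5. The ring centres C5, C1, C2 and C3 are contiguous and alternate in orientation (every neighbouring pair trans), so that once one of them is fixed absolutely the others can in principle be set by equilibration. The two acyl C3 centres are remote from the core and need reagent control. The four aldehydes (two enolisable CH2CHO groups and two E-ethylidene enals that carry the acyl stereocentre on their α-carbon) and the free 1,3-diol will not survive strong base, hydride, oxidants or nucleophiles, so they must travel masked and be released last. The enabling feature lies in the cyclopentane ring: C1, C2, C3 and the CH2O carbon are the four carbons of 2-methylbutanedial, and C4, C5 and the arm are a two-carbon acceptor. Because C4 bears only hydrogen, a nitro group can sit there as a traceless activator, which makes the core the product of an aldehyde–nitroalkene Michael addition followed by a Henry ring closure.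

## Retrosynthesis

No skeletal bond is cut between 25 and 24. The four aldehydes are carried as dimethyl acetals and the 1,3-diol as its isopropylidene ketal, so that one mild aqueous-acid treatment of 24 releases everything. Choosing masks that all fall to the same reagent avoids a sequence of late deprotections on a tetra-aldehyde.

The two ester C–O bonds of 24 are cut to give core diol 13 and two equivalents of acid 23. Building the chains on the core is the neighbouring option, but it puts two catalyst-controlled events on valuable material. Cutting at the esters lets the enantiopurity of 23 be checked before it meets 13. The forward step must acylate a hindered secondary alcohol, which is tolerable because 23 has no α-stereocentre to lose.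

Diol 13 is traced to nitro diol 12 (C4–N bond) and then to nitro aldehyde 11 (aldehyde reduction). The nitro group at the future CH2 and the aldehyde at the future CH2O are the activating groups of the annulation; their removal asks only for a hydride reduction and a radical denitration.

The key cut opens the ring of 11 at C3–C4 (Henry) to the open-chain adduct 10, and then at C1–C5 (Michael) to racemic 2-methylbutanedial 9 and nitroalkene 5. Two bonds, the ring and all five ring stereocentres arise in one operation from a racemic C5 dialdehyde and an achiral C8 nitroalkene that already carries the protected arm. The forward reaction must do three things: fix C5 by catalyst control, form the enamine only at the unbranched aldehyde, and let C1, C2 and C3 settle to the all-trans array by enolisation and reversible Henry closure. A cut that leaves the methyl group for later alkylation would meet a regiochemistry problem at a cyclopentanone, so the methyl is brought in with the dialdehyde.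

Dialdehyde 9 is the hydrolysis product of 2,5-dimethoxy-3-methyltetrahydrofuran 8. This comes by hydrogenation of dihydrofuran 7, itself the oxidative methoxylation product of 3-methylfuran 6. The sequence mirrors the standard route to the unsubstituted 1,4-dialdehyde and stores the unstable 9 as a stable acetal until needed.

Nitroalkene 5 is cut at the C=C bond to nitro alcohol 4, and 4 at its C–C bond to aldehyde 2 and nitromethane 3 (Henry). Aldehyde 2 is the oxidation product of the alcohol 1, which is bought.

Acid 23 is cut at its C2–C3 bond. Decarboxylation and deallylation lead back through malonic acid 22 to diallyl ester 21; its acetal is removed to aldehyde 20; and a conjugate addition disconnects 20 into dienal 18 and diallyl malonate 19. One amine-catalysed Michael addition then sets the acyl stereocentre and delivers the CH2CHO arm, with the ethylidene unit already in place. The forward step must add 1,4 and not 1,6 to the dienyl iminium ion.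

Dienal 18 is cut at the C3–C4 single bond (Heck) to vinyl iodide 16 and acrolein 17. Iodide 16 is the acetal of (Z)-2-iodobut-2-enal 15, made by α-iodination of crotonaldehyde 14. The alkene geometry of the final enals (methyl trans to the formyl carbon) is therefore fixed in the first step of this branch and carried through by stereoretentive chemistry.

## Roads not taken

Alternative 1: The acyl unit is cut between its C3 and the CH2 of the aldehyde arm, and both aldehydes of one chain are hidden in a dihydropyran. In the forward sense the enal A1, acting as a 1-oxadiene, and ethyl vinyl ether A2 combine in an inverse-demand hetero-Diels–Alder reaction under a chiral tridentate Schiff-base complex of trivalent chromium, (Schiff base)CrCl, to give the cis-dihydropyran A3.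
- Merits: the cycloaddition type is well established for β-alkyl enals, it sets the acyl stereocentre with catalyst control, and the ring is a compact mask for a 1,5-dialdehyde.
- Weak points: the ethylidene carbons and their E geometry must still be introduced at the enol-ether carbon; the silyloxyethyl arm must be oxidised twice to the acid; and two 2-alkoxydihydropyrans must be opened by acid at the end. The road also offers nothing for the core.
- Comparison: in stereochemical precedent this road is better than the dienal Michael addition used here. The chosen plan sets against it a five-step acid whose alkene geometry is fixed from the start, and the same amine catalyst family for both asymmetric steps.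

Alternative 2: Both acyl C2–C3 bonds are cut after the core is already acylated. Diol 13 would be converted into the bis(allyl malonate) A4, and both malonate carbons would add to two molecules of dienal A5 under a diarylprolinol silyl ether to give the bis-adduct A6.
- Merits: it is the most convergent option; no separate acid is made, and the hindered secondary alcohol is acylated with a cheap malonate half-ester.
- Weak points: two catalyst-controlled additions must succeed on a bulky, chiral nucleophile; any 1,6-addition or facial error gives diastereomers of a large molecule; the unsymmetrical malonates add two stereocentres that complicate analysis until decarboxylation; and A6 carries free aldehydes that need protection before the allyl esters are removed.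
- Comparison: in step count this road is better by about two steps. The chosen plan sets against it the chance to purify and assay acid 23 before it meets 13, and a simple symmetric malonate in the asymmetric step.

Key step: step 7

Assumption: alcohol 1 is treated as a purchased compound; it is the acetonide of 2-(hydroxymethyl)propane-1,3-diol and is one acetalisation away if not in stock.

Remark: CIP descriptors of the core change between intermediates because substituent priorities change; no centre is inverted after step 7. Compounds 11 and 12 are drawn as the C4 epimer expected to predominate; the other C4 epimer converges on 13 in step 9.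

## Route

Step 1
Reactants: 1 (2,2-dimethyl-1,3-dioxan-5-yl)methanol
Product: 2 2,2-dimethyl-1,3-dioxane-5-carbaldehyde
Conditions: TEMPO (10 mol %), PhI(OAc)2, CH2Cl2, rt
Reagents that add atoms: none
Why: Nitroxyl-catalysed alcohol oxidation stops at the aldehyde and runs without base, which matters because 2 is a β-alkoxy aldehyde that could open by elimination; no stereocentre is involved.

Step 2
Reactants: 2 2,2-dimethyl-1,3-dioxane-5-carbaldehyde; 3 nitromethane
Product: 4 1-(2,2-dimethyl-1,3-dioxan-5-yl)-2-nitroethan-1-ol (racemic)
Conditions: t-BuOK (10 mol %), THF/t-BuOH (1:1), 0 °C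
Reagents that add atoms: none
Why: Base-catalysed Henry (nitroaldol) addition of the nitronate of 3 to an unhindered aldehyde, a pure addition in which every atom of both partners ends in 4; nitromethane is taken in excess to drive the equilibrium and the surplus is evaporated unchanged. The new carbinol centre is racemic and disappears in step 3.

Step 3
Reactants: 4 1-(2,2-dimethyl-1,3-dioxan-5-yl)-2-nitroethan-1-ol
Product: 5 2,2-dimethyl-5-[(E)-2-nitroethenyl]-1,3-dioxane
Conditions: MsCl, Et3N, CH2Cl2, −20 → 0 °C
Reagents that add atoms: none
Why: Mesylation of the β-nitro alcohol and E1cB elimination give the conjugated nitroalkene, the E isomer being the stable one for a β-alkyl nitroalkene; the low temperature limits base-induced migration of the double bond toward the dioxane ring.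

Step 4
Reactants: 6 3-methylfuran
Product: 7 2,5-dimethoxy-3-methyl-2,5-dihydrofuran (cis/trans mixture)
Conditions: Br2, MeOH, Na2CO3, −40 → −10 °C
Reagents that add atoms: methanol, CO
Why: Oxidative 2,5-dimethoxylation of a furan, the classical entry to masked 1,4-dialdehydes: bromine activates the ring and methanol is captured at C2 and C5; the isomer mixture is of no consequence.

Step 5
Reactants: 7 2,5-dimethoxy-3-methyl-2,5-dihydrofuran
Product: 8 2,5-dimethoxy-3-methyltetrahydrofuran (mixture of stereoisomers)
Conditions: H2 (3 atm), Raney Ni, MeOH, rt
Reagents that add atoms: none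
Why: Heterogeneous hydrogenation of the ring alkene over nickel, the catalyst used for the parent dihydrofuran because it leaves the allylic acetal C–O bonds intact; the new methyl-bearing centre forms as a mixture and becomes the racemic, enolisable α-carbon of 9.

Step 6
Reactants: 8 2,5-dimethoxy-3-methyltetrahydrofuran
Product: 9 2-methylbutanedial (racemic)
Conditions: H2O, 90 °C; MeOH distilled off; extraction (CH2Cl2); used at once
Reagents that add atoms: water, O
Why: Hydrolysis of the cyclic bis-acetal in hot water, as practised for the unsubstituted 1,4-dialdehyde, releases 9; it is used immediately because it oligomerises on standing.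

Step 7
Reactants: 9 2-methylbutanedial (racemic); 5 2,2-dimethyl-5-[(E)-2-nitroethenyl]-1,3-dioxane
Product: 11 (1S,2R,3S,4R,5S)-5-(2,2-dimethyl-1,3-dioxan-5-yl)-3-hydroxy-2-methyl-4-nitrocyclopentane-1-carbaldehyde, via open-chain Michael adduct 10 (not isolated)
Conditions: (R)-2-[diphenyl(trimethylsilyloxy)methyl]pyrrolidine (10 mol %), 4-nitrophenol (10 mol %), MeCN, 0 °C → rt; then i-Pr2NEt, 0 °C → rt until the isomer composition is constant
Reagents that add atoms: none
Why: The amine condenses with the unbranched CH2CHO end of 9 to an E-enamine whose α-carbon (ring C1) adds to the β-carbon of 5 (ring C5) through the usual acyclic synclinal transition state, on the enamine face left open by the diphenyl(silyloxy)methyl group; hydrolysis returns the catalyst and gives 10. The (R)-catalyst is chosen by analogy with propanal and β-nitrostyrene, where the (S)-catalyst gives the 2R,3S adduct, the opposite sense at the nitroalkene carbon to that needed at C5; this catalyst-set centre cannot epimerise and anchors all the others. On addition of i-Pr2NEt the nitronate carbon (C4) attacks the second aldehyde (C3) in a 5-exo-trig closure; the closest known reaction is the diarylprolinol silyl ether Michael/Henry formal [3+2] annulation of butanedial with nitroalkenes. The syn Michael adduct corresponds to a ring with C1 and C5 substituents cis, so C1 must invert by enolisation α to the ring aldehyde; C2 epimerises through the enol of the branched aldehyde in 10; and C3 and C4 equilibrate by retro-Henry/Henry reaction and nitronate protonation. The expected resting point has C5, C1, C2 and C3 alternating all-trans, with the nitro group trans to the dioxanyl group and cis to the small hydroxyl, to which it can hydrogen-bond. The step needs enamine formation only at the unbranched aldehyde, which the slow condensation of α-branched aldehydes with this hindered amine secures; the dialdehyde is taken in excess over 5 because part of it self-condenses.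

Step 8
Reactants: 11 (1S,2R,3S,4R,5S)-5-(2,2-dimethyl-1,3-dioxan-5-yl)-3-hydroxy-2-methyl-4-nitrocyclopentane-1-carbaldehyde
Product: 12 [(1S,2R,3S,4R,5R)-5-(2,2-dimethyl-1,3-dioxan-5-yl)-3-hydroxy-2-methyl-4-nitrocyclopentyl]methanol
Conditions: NaBH4, MeOH, 0 °C
Reagents that add atoms: none
Why: Borohydride reduction of the aldehyde is faster than base-induced retro-Henry opening and does not touch an aliphatic nitro group; no stereocentre changes, and the epimerisable C1 is frozen.

Step 9
Reactants: 12 [(1S,2R,3S,4R,5R)-5-(2,2-dimethyl-1,3-dioxan-5-yl)-3-hydroxy-2-methyl-4-nitrocyclopentyl]methanol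
Product: 13 [(1S,2R,3R,5R)-5-(2,2-dimethyl-1,3-dioxan-5-yl)-3-hydroxy-2-methylcyclopentyl]methanol
Conditions: Bu3SnH (5 equiv), AIBN (0.5 equiv, in portions), toluene, 110 °C
Reagents that add atoms: none
Why: Radical chain denitration: the stannyl radical adds to a nitro oxygen, the adduct fragments to the secondary C4 radical and Bu3SnONO, and the radical takes hydrogen from Bu3SnH. A secondary nitro group needs excess hydride at reflux; the β-hydroxyl is retained because C–O β-scission is slow, and C4 becomes CH2 so its earlier configuration is irrelevant.

Step 10
Reactants: 14 (E)-but-2-enal (crotonaldehyde)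
Product: 15 (Z)-2-iodobut-2-enal
Conditions: I2, K2CO3, DMAP (20 mol %), THF/H2O (1:1), rt
Reagents that add atoms: iodine, II
Why: α-Iodination of an enal by amine-catalysed conjugate addition, iodination of the resulting enolate and loss of the amine; the product keeps methyl trans to the formyl group, which is the geometry required in the target.

Step 11
Reactants: 15 (Z)-2-iodobut-2-enal
Product: 16 (Z)-2-iodo-1,1-dimethoxybut-2-ene
Conditions: HC(OMe)3, MeOH, TsOH·H2O (2 mol %), rt
Reagents that add atoms: trimethyl orthoformate, COC(OC)OC; methanol, CO
Why: Acid-catalysed acetalisation with orthoformate as water scavenger masks the enal carbonyl so that it cannot act as a second iminium or Heck acceptor later; the alkene geometry is untouched.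

Step 12
Reactants: 16 (Z)-2-iodo-1,1-dimethoxybut-2-ene; 17 prop-2-enal (acrolein)
Product: 18 (2E,4E)-4-(dimethoxymethyl)hexa-2,4-dienal
Conditions: Pd(OAc)2 (5 mol %), Bu4NCl, NaHCO3, DMF, 40 °C
Reagents that add atoms: none
Why: Mizoroki–Heck vinylation of acrolein under ligand-free phase-transfer conditions: oxidative addition of the vinyl iodide with retention, insertion at the terminal carbon of acrolein and β-hydride elimination to the E enal, so the methyl group ends cis to the new vinyl group.

Step 13
Reactants: 18 (2E,4E)-4-(dimethoxymethyl)hexa-2,4-dienal; 19 bis(prop-2-enyl) propanedioate (diallyl malonate)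
Product: 21 bis(prop-2-enyl) 2-[(3S,4E)-4-(dimethoxymethyl)-1,1-dimethoxyhex-4-en-3-yl]propanedioate, via Michael adduct aldehyde 20 (not isolated)
Conditions: (R)-2-{bis[3,5-bis(trifluoromethyl)phenyl](trimethylsilyloxy)methyl}pyrrolidine (10 mol %), MeOH, 0 °C → rt; then HC(OMe)3, TsOH·H2O (0.3 equiv), 0 °C → rt
Reagents that add atoms: trimethyl orthoformate, COC(OC)OC; methanol, CO
Why: Iminium-ion Michael addition of a malonate to an enal: the s-trans E iminium ion of 18 is shielded on one face by the diaryl(silyloxy)methyl group, and with the (R)-catalyst the malonate should add to the β-carbon on the face that gives the 3S centre, the mirror image of the sense in which the (S)-catalyst delivers carbon nucleophiles to β-substituted enals. Addition at the β-carbon is expected over the δ-carbon, as is usual for dienyl iminium ions; acetalisation in the same pot masks the new aldehyde so both aldehyde equivalents are dimethyl acetals.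

Step 14
Reactants: 21 bis(prop-2-enyl) 2-[(3S,4E)-4-(dimethoxymethyl)-1,1-dimethoxyhex-4-en-3-yl]propanedioate
Product: 23 (3S,4E)-4-(dimethoxymethyl)-3-(2,2-dimethoxyethyl)hex-4-enoic acid, via substituted malonic acid 22 (not isolated)
Conditions: Pd(OAc)2 (5 mol %), PPh3 (20 mol %), HCO2H, Et3N, 1,4-dioxane, rt then 100 °C
Reagents that add atoms: none
Why: Zerovalent palladium formed in situ ionises both allyl esters to π-allyl complexes that formate reduces to propene, and the malonic acid then decarboxylates thermally through the cyclic six-membered transition state. The buffered, water-free medium spares the acetals, and the stereocentre is β to the carboxyl, so it cannot epimerise.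

Step 15
Reactants: 13 [(1S,2R,3R,5R)-5-(2,2-dimethyl-1,3-dioxan-5-yl)-3-hydroxy-2-methylcyclopentyl]methanol; 23 (3S,4E)-4-(dimethoxymethyl)-3-(2,2-dimethoxyethyl)hex-4-enoic acid (2.6 equiv)
Product: 24 [(1S,2R,3R,5R)-5-(2,2-dimethyl-1,3-dioxan-5-yl)-2-methyl-3-{[(3S,4E)-4-(dimethoxymethyl)-3-(2,2-dimethoxyethyl)hex-4-enoyl]oxy}cyclopentyl]methyl (3S,4E)-4-(dimethoxymethyl)-3-(2,2-dimethoxyethyl)hex-4-enoate
Conditions: EDC·HCl (3 equiv), DMAP (1 equiv), CH2Cl2, 0 °C → rt
Reagents that add atoms: none
Why: Steglich (carbodiimide/DMAP) esterification of the primary and the secondary hydroxyl with the same acid; because the acid has no α-stereocentre, the hindered secondary alcohol can be forced with excess acylpyridinium without risk of epimerisation, and the neutral conditions leave acetals and ketal alone.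

Step 16
Reactants: 24 the bis-ester of step 15
Product: 25 [(1S,2R,3R,5R)-5-(1,3-dihydroxypropan-2-yl)-3-{[(3S,4E)-4-formyl-3-(2-oxoethyl)hex-4-enoyl]oxy}-2-methylcyclopentyl]methyl (3S,4E)-4-formyl-3-(2-oxoethyl)hex-4-enoate (the target)
Conditions: 1 M aq HCl/THF (1:4), 0 °C → rt
Reagents that add atoms: water, O
Why: Acid-catalysed hydrolysis of the four dimethyl acetals and of the isopropylidene ketal in one operation; the esters survive dilute aqueous acid at this temperature, the acyl stereocentres are not α to any carbonyl and so cannot epimerise by enolisation, and the E enals are the stable geometry.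

## Compound list

1 | (2,2-dimethyl-1,3-dioxan-5-yl)methanol | OCC1COC(C)(C)OC1 | starting material
2 | 2,2-dimethyl-1,3-dioxane-5-carbaldehyde | O=CC1COC(C)(C)OC1 | intermediate
3 | nitromethane | C[N+](=O)[O-] | starting material
4 | 1-(2,2-dimethyl-1,3-dioxan-5-yl)-2-nitroethan-1-ol (racemic) | OC(C[N+](=O)[O-])C1COC(C)(C)OC1 | intermediate
5 | 2,2-dimethyl-5-[(E)-2-nitroethenyl]-1,3-dioxane | CC1(C)OCC(/C=C/[N+](=O)[O-])CO1 | intermediate
6 | 3-methylfuran | Cc1ccoc1 | starting material
7 | 2,5-dimethoxy-3-methyl-2,5-dihydrofuran (isomer mixture) | COC1OC(OC)C(C)=C1 | intermediate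
8 | 2,5-dimethoxy-3-methyltetrahydrofuran (isomer mixture) | COC1OC(OC)C(C)C1 | intermediate
9 | 2-methylbutanedial (racemic) | O=CCC(C)C=O | intermediate
10 | 2-[(1S)-1-(2,2-dimethyl-1,3-dioxan-5-yl)-2-nitroethyl]-3-methylbutanedial (epimers at both aldehyde α-carbons; not isolated) | O=CC(C(C)C=O)[C@@H](C[N+](=O)[O-])C1COC(C)(C)OC1 | intermediate
11 | (1S,2R,3S,4R,5S)-5-(2,2-dimethyl-1,3-dioxan-5-yl)-3-hydroxy-2-methyl-4-nitrocyclopentane-1-carbaldehyde | O=C[C@@H]1[C@@H](C)[C@H](O)[C@H]([N+](=O)[O-])[C@H]1C2COC(C)(C)OC2 | intermediate
12 | [(1S,2R,3S,4R,5R)-5-(2,2-dimethyl-1,3-dioxan-5-yl)-3-hydroxy-2-methyl-4-nitrocyclopentyl]methanol | OC[C@@H]1[C@@H](C)[C@H](O)[C@H]([N+](=O)[O-])[C@H]1C2COC(C)(C)OC2 | intermediate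
13 | [(1S,2R,3R,5R)-5-(2,2-dimethyl-1,3-dioxan-5-yl)-3-hydroxy-2-methylcyclopentyl]methanol | OC[C@@H]1[C@@H](C)[C@H](O)C[C@H]1C2COC(C)(C)OC2 | intermediate
14 | (E)-but-2-enal (crotonaldehyde) | C/C=C/C=O | starting material
15 | (Z)-2-iodobut-2-enal | C/C=C(\I)C=O | intermediate
16 | (Z)-2-iodo-1,1-dimethoxybut-2-ene | C/C=C(\I)C(OC)OC | intermediate
17 | prop-2-enal (acrolein) | C=CC=O | starting material
18 | (2E,4E)-4-(dimethoxymethyl)hexa-2,4-dienal | C/C=C(/C(OC)OC)\C=C\C=O | intermediate
19 | bis(prop-2-enyl) propanedioate (diallyl malonate) | C=CCOC(=O)CC(=O)OCC=C | starting material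
20 | bis(prop-2-enyl) 2-[(3S,4E)-4-(dimethoxymethyl)-1-oxohex-4-en-3-yl]propanedioate (not isolated) | C/C=C(/C(OC)OC)[C@@H](CC=O)C(C(=O)OCC=C)C(=O)OCC=C | intermediate
21 | bis(prop-2-enyl) 2-[(3S,4E)-4-(dimethoxymethyl)-1,1-dimethoxyhex-4-en-3-yl]propanedioate | C/C=C(/C(OC)OC)[C@@H](CC(OC)OC)C(C(=O)OCC=C)C(=O)OCC=C | intermediate
22 | 2-[(3S,4E)-4-(dimethoxymethyl)-1,1-dimethoxyhex-4-en-3-yl]propanedioic acid (not isolated) | C/C=C(/C(OC)OC)[C@@H](CC(OC)OC)C(C(=O)O)C(=O)O | intermediate
23 | (3S,4E)-4-(dimethoxymethyl)-3-(2,2-dimethoxyethyl)hex-4-enoic acid | C/C=C(/C(OC)OC)[C@@H](CC(OC)OC)CC(=O)O | intermediate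
24 | [(1S,2R,3R,5R)-5-(2,2-dimethyl-1,3-dioxan-5-yl)-2-methyl-3-{[(3S,4E)-4-(dimethoxymethyl)-3-(2,2-dimethoxyethyl)hex-4-enoyl]oxy}cyclopentyl]methyl (3S,4E)-4-(dimethoxymethyl)-3-(2,2-dimethoxyethyl)hex-4-enoate | C/C=C(/C(OC)OC)[C@@H](CC(OC)OC)CC(=O)OC[C@@H]1[C@@H](C)[C@H](OC(=O)C[C@H](CC(OC)OC)/C(C(OC)OC)=C\C)C[C@H]1C2COC(C)(C)OC2 | intermediate
25 | [(1S,2R,3R,5R)-5-(1,3-dihydroxypropan-2-yl)-3-{[(3S,4E)-4-formyl-3-(2-oxoethyl)hex-4-enoyl]oxy}-2-methylcyclopentyl]methyl (3S,4E)-4-formyl-3-(2-oxoethyl)hex-4-enoate | C/C=C(/C=O)[C@@H](CC=O)CC(=O)OC[C@@H]1[C@@H](C)[C@H](OC(=O)C[C@H](CC=O)/C(C=O)=C\C)C[C@H]1C(CO)CO | target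

## Step count and risk

Total: 16 steps. Longest linear sequence: 8 steps (1, 2, 3, 7, 8, 9, 15, 16; the dialdehyde line 4, 5, 6, 7, 8, 9, 15, 16 is equally long). The acid branch (10–14) joins at step 15.

Step 7 (key step). The most likely failure is incomplete stereoconvergence. The Michael addition with the parent dialdehyde is established, but equilibration of the methyl-bearing C2 and of the carbinol C3 to the all-trans array has not been tested. The all-trans isomer and the isomer with hydroxyl cis to methyl may be close in energy. Self-condensation of the dialdehyde can also erode conversion. The fallback replaces thermodynamic control in the cascade by thermodynamic control at a ketone. It sets out from 13, obtained as a C2/C3 epimer mixture after steps 8 and 9, and returns to 13 as a single isomer. The primary hydroxyl is silylated selectively (TBSCl, imidazole, 0 °C) to the primary tert-butyldimethylsilyl ether F1. Oxidation of the secondary alcohol with DMP gives the cyclopentanone, which DBU equilibrates at its now enolisable C2 to the trans-methyl ketone F2. Dissolving-metal reduction (Li, NH3, t-BuOH, −78 °C), which favours the more stable carbinol trans to the adjacent methyl group, gives the silyl ether alcohol F3. Bu4NF then returns 13.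

Step 13. The process at risk is regio- and face-selection on a dienyl iminium ion with a branched γ-carbon: addition at the δ-carbon, or poor shielding at the hindered β-carbon, would lower yield or enantiopurity. The fallback changes from catalyst to auxiliary control and reverses the polarity of the bond construction, so only one electrophilic site exists. It sets out from 16 and returns at 23. The known (R)-3-acryloyl-4-phenyl-1,3-oxazolidin-2-one and 4,4-dimethoxybut-1-ene are joined by cross-metathesis with the second-generation Grubbs catalyst (H2IMes)(PCy3)Cl2Ru=CHPh to give the enoyl imide F4. Iodide 16 is converted (t-BuLi, Et2O, −78 °C; MgBr2·OEt2; CuBr·SMe2) into an alkenylcopper reagent. This adds to the chelated s-cis imide on the face opposite the phenyl group to give the conjugate adduct F5, and LiOH/H2O2 releases 23 and the auxiliary.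

Step 9. The chain may fail to propagate: C–N fragmentation from a secondary, unactivated nitro group is slow, so conversion may stall or the nitro group may be only partly reduced. The fallback removes nitrogen by a non-radical route from the amine. It sets out from 12 and returns at 13. Nickel boride reduction (NaBH4, NiCl2·6H2O, MeOH, 0 °C) gives the amino diol F6. Treatment with the anomeric amide N-(benzyloxy)-N-(pivaloyloxy)-4-(trifluoromethyl)benzamide (MeCN, 45 °C) converts the primary amine through an isodiazene into the C–H compound with loss of N2; this reagent tolerates free hydroxyls.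

Step 12. Acrolein may polymerise faster than the α-branched vinyl iodide inserts, and the unsaturated acetal may suffer at 40 °C in DMF. The fallback builds the diene by carbonyl olefination instead of cross-coupling. It sets out from 16 and returns at 18. Iodine–lithium exchange (t-BuLi, Et2O, −78 °C) with retention and quenching with DMF give the aldehyde (E)-2-(dimethoxymethyl)but-2-enal F7. A Wittig reaction with Ph3P=CHCHO (toluene, 60 °C) then gives the E enal 18.

Step 16. Once freed, the aldehydes may undergo acid-driven side reactions: acetal exchange with the liberated 1,3-diol, or aldol condensation of the CH2CHO groups. The fallback changes from global to staged unmasking, with an isolable intermediate. It sets out from 24 and returns at 25. Acetal exchange in wet acetone with pyridinium tosylate, a medium in which the isopropylidene ketal is retained, gives the tetra-aldehyde ketal F8. The ketal alone is then removed with cold 60% aqueous AcOH, so each stage can be stopped at the first sign of damage.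

## Further compounds

F1 | step 7 | tert-butyl{[(1S,5R)-5-(2,2-dimethyl-1,3-dioxan-5-yl)-3-hydroxy-2-methylcyclopentyl]methoxy}dimethylsilane (C2/C3 epimer mixture) | CC(C)(C)[Si](C)(C)OC[C@@H]1C(C)C(O)C[C@H]1C2COC(C)(C)OC2
F2 | step 7 | (2R,3S,4R)-3-{[tert-butyl(dimethyl)silyl]oxymethyl}-4-(2,2-dimethyl-1,3-dioxan-5-yl)-2-methylcyclopentan-1-one | CC(C)(C)[Si](C)(C)OC[C@@H]1[C@@H](C)C(=O)C[C@H]1C2COC(C)(C)OC2
F3 | step 7 | (1R,2R,3S,4R)-3-{[tert-butyl(dimethyl)silyl]oxymethyl}-4-(2,2-dimethyl-1,3-dioxan-5-yl)-2-methylcyclopentan-1-ol | CC(C)(C)[Si](C)(C)OC[C@@H]1[C@@H](C)[C@H](O)C[C@H]1C2COC(C)(C)OC2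
F4 | step 13 | (R)-3-[(E)-5,5-dimethoxypent-2-enoyl]-4-phenyl-1,3-oxazolidin-2-one | COC(OC)C/C=C/C(=O)N1[C@H](c2ccccc2)COC1=O
F5 | step 13 | (R)-3-[(3S,4E)-4-(dimethoxymethyl)-3-(2,2-dimethoxyethyl)hex-4-enoyl]-4-phenyl-1,3-oxazolidin-2-one | C/C=C(/C(OC)OC)[C@@H](CC(OC)OC)CC(=O)N1[C@H](c2ccccc2)COC1=O
F6 | step 9 | [(1S,2R,3S,4R,5R)-4-amino-5-(2,2-dimethyl-1,3-dioxan-5-yl)-3-hydroxy-2-methylcyclopentyl]methanol | OC[C@@H]1[C@@H](C)[C@H](O)[C@H](N)[C@H]1C2COC(C)(C)OC2
F7 | step 12 | (E)-2-(dimethoxymethyl)but-2-enal | C/C=C(/C(OC)OC)C=O
F8 | step 16 | [(1S,2R,3R,5R)-5-(2,2-dimethyl-1,3-dioxan-5-yl)-3-{[(3S,4E)-4-formyl-3-(2-oxoethyl)hex-4-enoyl]oxy}-2-methylcyclopentyl]methyl (3S,4E)-4-formyl-3-(2-oxoethyl)hex-4-enoate | C/C=C(/C=O)[C@@H](CC=O)CC(=O)OC[C@@H]1[C@@H](C)[C@H](OC(=O)C[C@H](CC=O)/C(C=O)=C\C)C[C@H]1C2COC(C)(C)OC2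
A1 | alternative 1 | (E)-5-{[tert-butyl(dimethyl)silyl]oxy}pent-2-enal | CC(C)(C)[Si](C)(C)OCC/C=C/C=O
A2 | alternative 1 | ethoxyethene (ethyl vinyl ether) | C=COCC
A3 | alternative 1 | (2R,4R)-2-ethoxy-4-(2-{[tert-butyl(dimethyl)silyl]oxy}ethyl)-3,4-dihydro-2H-pyran | CC(C)(C)[Si](C)(C)OCC[C@@H]1C[C@H](OCC)OC=C1
A4 | alternative 2 | diol 13 esterified at both hydroxyls with 3-oxo-3-(prop-2-enoxy)propanoic acid (core bis(allyl malonate)) | C=CCOC(=O)CC(=O)OC[C@@H]1[C@@H](C)[C@H](OC(=O)CC(=O)OCC=C)C[C@H]1C2COC(C)(C)OC2
A5 | alternative 2 | (2E,4E)-4-({[tert-butyl(dimethyl)silyl]oxy}methyl)hexa-2,4-dienal | C/C=C(/CO[Si](C)(C)C(C)(C)C)\C=C\C=O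
A6 | alternative 2 | bis-Michael adduct of A4 with two molecules of A5, each malonate carbon bonded to C3 of a (3S,4E)-4-(silyloxymethyl)-1-oxohex-4-en-3-yl unit, epimeric at the malonate carbons | C/C=C(/CO[Si](C)(C)C(C)(C)C)[C@@H](CC=O)C(C(=O)OCC=C)C(=O)OC[C@@H]1[C@@H](C)[C@H](OC(=O)C(C(=O)OCC=C)[C@H](CC=O)/C(CO[Si](C)(C)C(C)(C)C)=C\C)C[C@H]1C2COC(C)(C)OC2
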